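What excess of Yx over Vo should this flask hold at the asked time, given that Eb and Ym stay so close together?

| flask | Eb | Ym | Jo | Qo | Ly | Ej | remark | time |
|---|---|---|---|---|---|---|---|---|
| Monday's | 25 mM | 25 mM | 62.5 mM | 0.10 mM | 0.25 mM | 0.31 mM | run made earlier |  |
| Saturday's | 25 mM | 25 mM | 62.5 mM | 0.10 mM | 0.25 mM | 0.69 mM | run made earlier |  |
| Sunday's | 38 mM | 38 mM | 62.5 mM | 0.10 mM | 0.25 mM | 0.46 mM | run made earlier |  |
| flask | 25 mM | 25 mM | 62.5 mM | 0.10 mM | 0.25 mM | 0.46 mM |  | 6.0 h |

- Monday's (time / h: Eb / %, Ym / %): 1.00: 46.4, 47.3; 2.00: 45.1, 47.5; 3.00: 44.0, 46.0; 4.00: 44.1, 46.0; 5.00: 44.0, 45.1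
- Saturday's (time / h: Eb / %, Ym / %): 0.417: 47.4, 49.2; 0.667: 47.7, 48.4; 1.33: 46.3, 48.3; 2.50: 44.5, 46.5; 5.00: 44.7, 44.5
- Sunday's (time / h: Eb / %, Ym / %): 0.417: 47.5, 49.1; 0.667: 47.1, 48.2; 1.33: 46.0, 48.2; 2.50: 45.5, 47.0; 5.00: 45.0, 45.5

(each reading ± 0.5 percentage points)

- Qo is single-handed; Eb and Ym are mirror images of each other, charged as a racemate, each of them at the stated concentration
- the numbers in the tables scatter with a standard deviation of 0.5 percentage points
- an excess is the difference of the two amounts in percent of their sum
- an excess is below zero if the other one leads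

1. part of the Eb and Ym charged together that has reacted at 6.0 h
2. excess of Yx over Vo in the product at 6.0 h
3. excess of Ym over Eb among what is left of the two at 6.0 h

I read the first and last rows of Saturday's and Sunday's tables. In the first rows Ym led Eb by 1.8 percentage points and 1.6 points, against a scatter of 0.5 points per reading, while the two together had lost 3.4 points and 3.4 points. Pooled, gap over loss gave 50.0%, a soft reading of the product excess at nearly equal Eb and Ym, amounting to a selectivity factor of 3.00.

In the last rows the two gaps summed to 0.3 points, less than the 3.4 points of the first rows. So I treated the substrate excess as a small correction. One minus the square of that reading gave 0.750, the slip: points of product excess lost per point of substrate excess. The first rows' substrate excess of 1.76% cost 1.3 points, so I committed to an eP of 48.7%.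

The forecast said c 11.5%, eP 40%, eS 0.6%, reasoning: “The product would then keep its excess even as the substrate excess fades.” My eP stood above it.

The flask gave c 11.5%, eP 46.0%, eS 0.901%: the forecast's eP lay 6 points low, mine 2.7 points high.

    Jo + Qo + Eb → Qo + Yx (k = 383 /M²/min)
    Jo + Qo + Ym → Qo + Vo (k = 138 /M²/min)
    Eb + Ly ⇌ Ym + Ly, rate k3*[Ly]*[Eb] forward; the back reaction follows from the equilibrium constant (k = 26.0 /M/min)
    Ly + Ej ⇌ LyEj (K = 1030 /M, k = 38.2 /M/min)
    2 Qo → Ty (k = 154 /M/min)
    Jo + Qo → JoQo (k = 0.00611 /M/min)

At 1.18 h this flask used Eb for Yx at 0.15 of the forward rate at which Eb turned into Ym. At 6.0 h its eS times the slip came to 0.68 points, small beside its eP.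

In the neighbour flask with 0.12 mM of Ej, eS was 0.651%, so the slip estimated the excess of the product forming at 6.0 h at 0.19 points above that in this flask. That is no estimate of eP, which counts the product of the whole run: this flask had made half of its Yx by 1.20 h. The computed eP there is 46.1%.

The numbers in the tables stem from a simulated flask with constants of no real substance; scatter was added.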